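**Retrosynthetic overview**

- The strategy rests on the two-carbon bridge C(=O)–C(CH3)(O) of the bicyclo[2.2.2]octenone. It joins the methyl-bearing bridgehead to the carbinol bridgehead, and its ether oxygen is tied through CH2 to the ring CH (tetrahydrofuran). Cutting C(CH3)(O)–C(OH) (aldol) and C(CH3)–C(=O) (acyl) leads to the phenyl lactate ether 13, in which only the CH2O-bearing carbon C6 carries the stereochemical information.
- 13 comes from the 2-unsubstituted 4-pyranone 11 by ligand-controlled conjugate addition of phenyl at C2, under neutral conditions, as the last step before the cascade.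
- 11 comes from pyranone 3 by dianion alkylation at C6 with a lactate-derived α-chloro ether (the C6 epimers are diastereomers and are separated), lateral methylation at C8 and ester exchange. 3 comes from 2-acetyldimedone and a one-carbon amide acetal, so the position of the ring oxygen is fixed by symmetry before any substituent is introduced.
- Ring order: cyclohexanedione (bought), 4-pyranone (step 1), bridged seven-membered keto ether, then tetrahydrofuran and bicyclo[2.2.2]octenone together (step 8).

Key step: step 8

Remark: step 3 forms both C6 epimers and only the (6R) diastereomer 7 is carried on, the (6S) diastereomer being discarded after chromatography; step 4 gives both C8 epimers, which are carried together and drawn as the 6,8-cis one because this centre becomes the planar dienolate carbon in step 8; in step 7 the (S) ligand is assumed, by analogy with chromone, to give (2R), and its enantiomer is used if the sense is the opposite.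

Step 1
Reactants: 1 2-acetyl-5,5-dimethylcyclohexane-1,3-dione (2-acetyldimedone)
Product: 3 7,7-dimethyl-7,8-dihydro-4H-chromene-4,5(6H)-dione, via dimethylaminoacryloyl trione 2 (not isolated)
Conditions: Me2NCH(OMe)2 (1.5 equiv), PhMe, 100 °C; then AcOH, 80 °C
Reagents that add atoms: N,N-dimethylformamide dimethyl acetal, COC(OC)N(C)C
Why: The acetyl methyl of the triketone condenses with the amide acetal to the enaminone 2 and acid then closes the 4-pyranone by addition of the enol oxygen to the enaminone β-carbon with loss of dimethylamine (enaminone route to chromones); because the two ring carbonyls of 1 are equivalent only one pyranone can form, and no stereocenter is created.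

Step 2
Reactants: 4 tert-butyl (2S)-2-hydroxypropanoate (tert-butyl (S)-lactate)
Product: 5 tert-butyl (2S)-2-[(methylsulfanyl)methoxy]propanoate
Conditions: Me2S (8 equiv), (PhCO2)2 (4 equiv), MeCN, 0 °C
Reagents that add atoms: dimethyl sulfide, CSC
Why: Pummerer-type methylthiomethylation of the secondary hydroxyl by the sulfonium species formed from dimethyl sulfide and dibenzoyl peroxide (MTM ether formation) should proceed under near-neutral conditions that leave the tert-butyl ester and the lactate stereocenter untouched.

Step 3
Reactants: 3 7,7-dimethyl-7,8-dihydro-4H-chromene-4,5(6H)-dione; 5 tert-butyl (2S)-2-[(methylsulfanyl)methoxy]propanoate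
Product: 7 tert-butyl (2S)-2-{[(6R)-7,7-dimethyl-4,5-dioxo-5,6,7,8-tetrahydro-4H-chromen-6-yl]methoxy}propanoate, via chloromethyl ether 6 (not isolated)
Conditions: 5: SO2Cl2 (1.05 equiv), CH2Cl2, −78 → 0 °C, then evaporation; 3: LiN(iPr)2 (2.0 equiv), THF, −78 → −40 °C; then crude 6, −78 °C; sat. aq. NH4Cl; chromatography on SiO2
Reagents that add atoms: none
Why: Chlorinolysis of the O,S-acetal 5 gives the α-chloro ether 6, while in 3 the first equivalent of amide removes the lateral C8–H (anion conjugated to both carbonyls) and the second forms the C5–C6 enolate, so that the dianion is alkylated at its less stabilised C6 site (β-diketone-type dianion alkylation) and C8 is left free; C6 forms without facial control, but as the arm carries the (S)-lactate centre the two C6 epimers are diastereomers, and chromatography should deliver the (6R) isomer 7 free of its (6S) epimer, which is not carried further.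

Step 4
Reactants: 7 tert-butyl (2S)-2-{[(6R)-7,7-dimethyl-4,5-dioxo-5,6,7,8-tetrahydro-4H-chromen-6-yl]methoxy}propanoate
Product: 8 tert-butyl (2S)-2-{[(6R,8R)-7,7,8-trimethyl-4,5-dioxo-5,6,7,8-tetrahydro-4H-chromen-6-yl]methoxy}propanoate (accompanied by its 8S epimer)
Conditions: LiN(SiMe3)2 (1.05 equiv), THF, −78 °C; MeI (1.5 equiv), −78 → −30 °C
Reagents that add atoms: iodomethane, CI
Why: Lateral deprotonation of the 2-alkyl-4-pyranone at C8, the only proton whose anion is delocalised into both carbonyls, followed by C-methylation at this exocyclic-type carbon restores the pyranone (lateral alkylation of 4-pyranones), while the anionic substrate is not enolised further at C6 and its tert-butyl ester is too poor an acyl donor to be attacked at −78 °C; the new C8 centre arises as both epimers, which is harmless because it is planarised in step 8.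

Step 5
Reactants: 8 tert-butyl (2S)-2-{[(6R,8R)-7,7,8-trimethyl-4,5-dioxo-5,6,7,8-tetrahydro-4H-chromen-6-yl]methoxy}propanoate
Product: 9 (2S)-2-{[(6R,8R)-7,7,8-trimethyl-4,5-dioxo-5,6,7,8-tetrahydro-4H-chromen-6-yl]methoxy}propanoic acid
Conditions: CF3CO2H–CH2Cl2 (1:3), 0 °C → rt
Reagents that add atoms: none
Why: Acidolysis of the tert-butyl ester by the E1 loss of 2-methylpropene should leave the pyranone, the β-alkoxy ketone and the C6 centre unchanged, since no base is present and the ketone is slow to enolise in this medium.

Step 6
Reactants: 9 (2S)-2-{[(6R,8R)-7,7,8-trimethyl-4,5-dioxo-5,6,7,8-tetrahydro-4H-chromen-6-yl]methoxy}propanoic acid; 10 phenol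
Product: 11 phenyl (2S)-2-{[(6R,8R)-7,7,8-trimethyl-4,5-dioxo-5,6,7,8-tetrahydro-4H-chromen-6-yl]methoxy}propanoate
Conditions: N-(3-dimethylaminopropyl)-N′-ethylcarbodiimide hydrochloride (EDC·HCl, 1.3 equiv), 4-(dimethylamino)pyridine (0.1 equiv), CH2Cl2, 0 °C → rt
Reagents that add atoms: none
Why: Carbodiimide activation of the acid with nucleophilic catalysis (Steglich esterification) should give the aryl ester that later serves as acyl donor, and the medium is not basic enough to ionise C8–H, so the ester is not consumed by premature ring closure.

Step 7
Reactants: 11 phenyl (2S)-2-{[(6R,8R)-7,7,8-trimethyl-4,5-dioxo-5,6,7,8-tetrahydro-4H-chromen-6-yl]methoxy}propanoate; 12 phenylboronic acid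
Product: 13 phenyl (2S)-2-{[(2R,6R,8R)-7,7,8-trimethyl-4,5-dioxo-2-phenyl-3,4,5,6,7,8-hexahydro-2H-chromen-6-yl]methoxy}propanoate
Conditions: Pd(OCOCF3)2 (5 mol %), (S)-4-tert-butyl-2-(pyridin-2-yl)-4,5-dihydro-1,3-oxazole (6 mol %), NH4PF6 (30 mol %), H2O (5 equiv), ClCH2CH2Cl, 60 °C
Reagents that add atoms: none
Why: Transmetalation gives a cationic aryl–palladium species (divalent palladium throughout) that adds across the only unhindered enone carbon–carbon double bond with phenyl going to C2, and protonolysis of the palladium enolate releases the ketone (asymmetric conjugate addition of arylboronic acids, known for chromones); the pyridine–oxazoline ligand and not the remote C6 centre should choose the face and so set C2 as (R), while the neutral medium spares the phenyl ester and the epimerisable C6.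

Step 8
Reactants: 13 phenyl (2S)-2-{[(2R,6R,8R)-7,7,8-trimethyl-4,5-dioxo-2-phenyl-3,4,5,6,7,8-hexahydro-2H-chromen-6-yl]methoxy}propanoate
Product: 15 CNP0322161.2 (target cage hydroxy diketone), via bridged C8-acyl keto ether 14 (not isolated)
Conditions: LiN(SiMe3)2 (2.4 equiv), THF, −78 → −20 °C; sat. aq. NH4Cl, −78 °C
Reagents that add atoms: none
Why: LiN(SiMe3)2 first removes C8–H, the most acidic proton because its anion is delocalised through C8a=C4a into both the C4 and the C5 carbonyl, and this γ-dienolate attacks the phenyl ester that the C6–CH2–O tether holds over the same ring face (7-exo-trig acyl substitution with loss of phenoxide), a vinylogous Dieckmann condensation that gives the bridged ketone 14 with C8 quaternary. A second equivalent of base enolises the new α-alkoxy ketone toward the former lactate carbon, and this enolate adds across the ring to the C5 ketone in an intramolecular aldol addition that is 5-exo-trig for the tetrahydrofuran and 6-(enolendo)-exo-trig for the carbocycle, so closing the bicyclo[2.2.2]octenone. The closest known reaction type is the Dieckmann-type C-acylation of extended (vinylogous ester) enolates by aryl esters followed by a transannular aldol addition. All three new centres are controlled by C6: its three-atom tether reaches C8 and then C5 only from its own face, which fixes the methyl-bearing bridgehead, the carbinol bridgehead and, through the cis-fused tetrahydrofuran, the ether-bearing carbon, whereas the lactate and C8 centres of 13 are erased on the way. The step needs acylation at C8 and not at C4a or oxygen and it needs C6 and C3 to stay un-enolised: acylation at C4a or oxygen should be reversible under the phenoxide released (retro-Claisen of a non-enolisable triacylmethane, acyl return from the enol ester) while the C8 product is drained by the aldol step, and once the substrate is an anion further deprotonation at C6 (β-elimination of the arm) or C3 (ring opening at C2) should be slow between −78 and −20 °C when little excess base is present.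

**Compound list**

1 | 2-acetyl-5,5-dimethylcyclohexane-1,3-dione (2-acetyldimedone) | CC(=O)C1C(=O)CC(C)(C)CC1=O | starting material
2 | 2-[(E)-3-(dimethylamino)prop-2-enoyl]-5,5-dimethylcyclohexane-1,3-dione | CN(C)/C=C/C(=O)C1C(=O)CC(C)(C)CC1=O | intermediate
3 | 7,7-dimethyl-7,8-dihydro-4H-chromene-4,5(6H)-dione | O=C1C=COC2=C1C(=O)CC(C)(C)C2 | intermediate
4 | tert-butyl (2S)-2-hydroxypropanoate | CC(C)(C)OC(=O)[C@H](C)O | starting material
5 | tert-butyl (2S)-2-[(methylsulfanyl)methoxy]propanoate | CC(C)(C)OC(=O)[C@H](C)OCSC | intermediate
6 | tert-butyl (2S)-2-(chloromethoxy)propanoate | CC(C)(C)OC(=O)[C@H](C)OCCl | intermediate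
7 | tert-butyl (2S)-2-{[(6R)-7,7-dimethyl-4,5-dioxo-5,6,7,8-tetrahydro-4H-chromen-6-yl]methoxy}propanoate | CC1(C)[C@H](CO[C@@H](C)C(=O)OC(C)(C)C)C(=O)C2=C(OC=CC2=O)C1 | intermediate
8 | tert-butyl (2S)-2-{[(6R,8R)-7,7,8-trimethyl-4,5-dioxo-5,6,7,8-tetrahydro-4H-chromen-6-yl]methoxy}propanoate (8S epimer present) | CC1(C)[C@H](CO[C@@H](C)C(=O)OC(C)(C)C)C(=O)C2=C(OC=CC2=O)[C@@H]1C | intermediate
9 | (2S)-2-{[(6R,8R)-7,7,8-trimethyl-4,5-dioxo-5,6,7,8-tetrahydro-4H-chromen-6-yl]methoxy}propanoic acid (8S epimer present) | CC1(C)[C@H](CO[C@@H](C)C(=O)O)C(=O)C2=C(OC=CC2=O)[C@@H]1C | intermediate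
10 | phenol | Oc1ccccc1 | starting material
11 | phenyl (2S)-2-{[(6R,8R)-7,7,8-trimethyl-4,5-dioxo-5,6,7,8-tetrahydro-4H-chromen-6-yl]methoxy}propanoate (8S epimer present) | CC1(C)[C@H](CO[C@@H](C)C(=O)Oc2ccccc2)C(=O)C2=C(OC=CC2=O)[C@@H]1C | intermediate
12 | phenylboronic acid | OB(O)c1ccccc1 | starting material
13 | phenyl (2S)-2-{[(2R,6R,8R)-7,7,8-trimethyl-4,5-dioxo-2-phenyl-3,4,5,6,7,8-hexahydro-2H-chromen-6-yl]methoxy}propanoate (8S epimer present) | CC1(C)[C@H](CO[C@@H](C)C(=O)Oc2ccccc2)C(=O)C2=C(O[C@@H](c3ccccc3)CC2=O)[C@@H]1C | intermediate
14 | bridged keto ether from acylation at C8: the (2R)-2-phenyl-dihydropyranone-fused cyclohexenone of 13 in which C6 and the now quaternary, methyl-bearing C8 are spanned on one face by CH2–O–CH(CH3)–C(=O) (seven-membered oxacycle), C5 ketone still free | CC1(C)[C@@H]2CO[C@@H](C)C(=O)[C@@]1(C)C1=C(C(=O)C[C@H](c3ccccc3)O1)C2=O | intermediate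
15 | CNP0322161.2: bicyclo[2.2.2]oct-5-en-2-one with CH3 on bridgehead C1 (R), CH3 and ether oxygen on C3 (S), OH on bridgehead C4 (R), gem-dimethyl C7, C8 (R) joined to the C3 oxygen through CH2 (tetrahydrofuran), and a (2R)-2-phenyl-2,3-dihydro-4H-pyran-4-one fused at C5=C6 with its ring oxygen on C6 | CC1(C)[C@@H]2CO[C@]3(C)C(=O)[C@@]1(C)C1=C(C(=O)C[C@H](c4ccccc4)O1)[C@]23O | target

**Step count and risks**

Total number of steps: 8. Longest linear sequence: 7 steps (steps 1, 3, 4, 5, 6, 7 and 8 from compound 1; the branch from 4 is equally long).

Steps most likely to fail, riskiest first: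

Step 8. What may go wrong: deprotonation at C3 followed by opening of the dihydropyranone and loss of configuration at C2; acylation of the dienolate at oxygen or at C4a in place of C8 without return; β-elimination of the arm after enolisation at C6. Fallback: the ring closure is moved one step earlier and sets out from 11. There C3 is sp2, C2 is not yet a stereocentre, and C-acylation of the lateral anion of a 2-alkyl-4-pyranone by esters is the established course. LiN(SiMe3)2 (2.4 equiv) in THF from −78 to 0 °C should give the cage pyranone F1, which has the bridge, tetrahydrofuran and tertiary alcohol of 15 but keeps the C2=C3 double bond. Phenyl is then added to C2 of the cage pyranone F1 with phenylboronic acid 12 under the palladium conditions of step 7, which comes back to the route at 15.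

Step 3. What may go wrong: alkylation of the enolate at oxygen by the hard α-chloro ether; attack of the dianion or of residual amide on the ester carbonyl or the lactate C–H, which would blur the diastereomer separation. Fallback: setting out from 3, the same dianion is trapped with gaseous formaldehyde (aldol addition) to give the racemic hydroxymethyl ketone F2. Its primary alcohol is then etherified without enolate chemistry by tert-butyl (2R)-2-{[(trifluoromethyl)sulfonyl]oxy}propanoate and 2,6-di-tert-butyl-4-methylpyridine in CH2Cl2 (SN2 with inversion to the (2S) ether). This should give 7 together with its (6S) epimer F3. The two diastereomers are separated by chromatography as in step 3, F3 is discarded, and the route is rejoined at 7.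

Step 7. What may go wrong: slow carbopalladation of the electron-rich pyranone with protodeboronation of the boronic acid; β-hydride elimination to the 2-phenylpyranone; weak facial discrimination at C2. Fallback: the aryl group is introduced before the ester exchange, setting out from 8, by the rhodium-catalysed Hayashi–Miyaura reaction (phenylboronic acid 12, Rh(acac)(C2H4)2, 2,2′-bis(diphenylphosphino)-1,1′-binaphthyl of the handedness that gives (2R), dioxane–H2O, 100 °C). This tolerates the tert-butyl ester and should give the dihydropyranone tert-butyl ester F4. CF3CO2H in CH2Cl2 then gives the acid F5, and esterification with phenol (EDC·HCl, 4-(dimethylamino)pyridine) comes back to the route at 13.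

Further compounds
F1 | step 8 | cage pyranone: compound 15 without the C2 phenyl group and with the C2=C3 double bond retained | CC1(C)[C@@H]2CO[C@]3(C)C(=O)[C@@]1(C)C1=C(C(=O)C=CO1)[C@]23O
F2 | step 3 | 6-(hydroxymethyl)-7,7-dimethyl-7,8-dihydro-4H-chromene-4,5(6H)-dione (racemic) | CC1(C)C(CO)C(=O)C2=C(OC=CC2=O)C1
F3 | step 3 | tert-butyl (2S)-2-{[(6S)-7,7-dimethyl-4,5-dioxo-5,6,7,8-tetrahydro-4H-chromen-6-yl]methoxy}propanoate (C6 epimer of 7) | CC1(C)[C@@H](CO[C@@H](C)C(=O)OC(C)(C)C)C(=O)C2=C(OC=CC2=O)C1
F4 | step 7 | tert-butyl (2S)-2-{[(2R,6R,8R)-7,7,8-trimethyl-4,5-dioxo-2-phenyl-3,4,5,6,7,8-hexahydro-2H-chromen-6-yl]methoxy}propanoate | CC1(C)[C@H](CO[C@@H](C)C(=O)OC(C)(C)C)C(=O)C2=C(O[C@@H](c3ccccc3)CC2=O)[C@@H]1C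
F5 | step 7 | (2S)-2-{[(2R,6R,8R)-7,7,8-trimethyl-4,5-dioxo-2-phenyl-3,4,5,6,7,8-hexahydro-2H-chromen-6-yl]methoxy}propanoic acid | CC1(C)[C@H](CO[C@@H](C)C(=O)O)C(=O)C2=C(O[C@@H](c3ccccc3)CC2=O)[C@@H]1C
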